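All runs come from a simulation for substances that don't exist; noise was put on by code.

Don't take the E charged for the E at work. In gamma, 0.65 mM of E meets 0.92 mM of L, and G reaches 0.4% at the last reading. So count the working catalyst, E charged minus L charged: 0.380 mM in the flask, against 0.840 mM in beta and 0.610 mM in epsilon.

| flask | Q | D | E | L | remark | time |
|---|---|---|---|---|---|---|
| beta | 0.10 M | 3.2 mM (held) | 1.3 mM | 0.46 mM | run made earlier |  |
| epsilon | 0.10 M | 3.2 mM (held) | 1.3 mM | 0.69 mM | run made earlier |  |
| gamma | 0.10 M | 3.2 mM (held) | 0.65 mM | 0.92 mM | run made earlier |  |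
| flask | 0.10 M | 3.2 mM (held) | 1.3 mM | 0.92 mM |  | 10 d |

| run | time / d | G / % |
|---|---|---|
| beta | 0.625 | 3.4 |
| beta | 1.67 | 7.0 |
| beta | 3.00 | 10.0 |
| beta | 5.00 | 14.6 |
| beta | 8.00 | 19.6 |
| beta | 10.0 | 22.8 |
| beta | 12.0 | 23.6 |
| epsilon | 0.625 | 2.8 |
| epsilon | 1.67 | 5.9 |
| epsilon | 3.00 | 9.0 |
| epsilon | 5.00 | 12.6 |
| epsilon | 8.00 | 17.0 |
| epsilon | 10.0 | 19.2 |
| epsilon | 12.0 | 21.9 |
| gamma | 2.50 | 0 |
| gamma | 5.00 | 0 |
| gamma | 8.00 | 0 |
| gamma | 10.0 | 0 |
| gamma | 12.0 | 0.4 |

(readings scatter by 0.3 percentage points)

- the G standing at 10 d, as a percentage of the Q charged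
- the change that raises the amount of G at 10 d, in percent of the Q charged most ("none" if none brings more than 2 percentage points) (dawn / midnight / summer / none)
- amount of G at 10 d, in percent of the Q charged, after summer

- the earlier runs were read with a standard deviation of 0.3 percentage points
- at the start none of D is in solution

- dawn: doubling the saturation concentration of D, all else as stated
- midnight: doubling the amount of E, all else as stated
- summer: doubling the transfer coefficient of D, all else as stated

First ask which numbers must be good. In this flask a relative error in E returns 3.42 times larger in the working catalyst, and one in L 2.42 times larger, while one in time enters once. Q never varied, so take it as charged. G rises from the first reading without a lag, so treat dissolved D as steady.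

Now integrate. Take Q's loss as pseudo-first-order, its pace proportional to working catalyst, so the gap below a ceiling of G shrinks as exp(−(w/wb)·t/T). Beta's readings at 5.00 d and 10.0 d give T = 8.67 d and a ceiling of 33.3%. Test this on epsilon: it gives 18.9% against 19.2% read. My flask figure is 13.5%. Doubling E adds 16 percentage points, and doubling saturation, if the pace follows D, adds 8 points, so I choose midnight. Summer stands nowhere in my formula, so I keep 13.5% there.

The forecast, holding that “L seems to kill E roughly 1:1”, gives 14.2%, midnight, and 14.8% after summer, its first figure above mine.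

The flask gives 15.3%, with midnight best at 12 points gained, dawn 8.3 points, and 16.8% after summer.

    G ⇌ Z (K = 2.30, k = 0.0696 h⁻¹)
    D ⇌ X, rate k2*(csat - [X]) (kL = 0.259 h⁻¹)
    Q + X + E → E + G (k = 2890 M⁻² h⁻¹)
    E + L → J (k = 5910 M⁻¹ h⁻¹)

Take away the passing of G into Z, both ways, and the flask holds 46.9% of G instead of 15.3%. At 10.0 d the flask's E stands at 29.2% of its charge and J at 70.8%, with L at 0%, and the working catalyst reckons 29.2%. Carry this to the neighbour flask charged with 0.0022 M of E: it reckons 58.2% and stands at 58.2%. That neighbour, given 27.6% by my formula, holds 25.8% of G.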